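Each electrophile seems to cost two nucleophiles, and you can read that from where the runs stall. With 1 equiv of nucleophile the delta run stands at 49.6% reacted at 30.0 h, and with 1.5 equiv the zeta run stands at 73.5%.

| flask | electrophile | nucleophile | protic impurity | remark | time |
|---|---|---|---|---|---|
| delta | 0.018 M | 1 equiv | 0.90 mM | run made earlier |  |
| zeta | 0.018 M | 1.5 equiv | 0.90 mM | run made earlier |  |
| gamma | 0.018 M | 2 equiv | 1.8 mM | run made earlier |  |
| flask | 0.018 M | 2.00 equiv | 0.900 mM |  | 2.0 d |

| run | time / h | electrophile / % | target / % |
|---|---|---|---|
| delta | 8.00 | 56.1 | 24.8 |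
| delta | 15.0 | 52.3 | 13.8 |
| delta | 20.0 | 51.4 | 10.2 |
| delta | 30.0 | 50.4 | 7.7 |
| zeta | 2.50 | 54.5 | 38.4 |
| zeta | 5.00 | 41.6 | 40.1 |
| zeta | 12.0 | 31.7 | 26.7 |
| zeta | 30.0 | 26.5 | 9.5 |
| gamma | 2.50 | 44.9 | 46.7 |
| gamma | 5.00 | 29.7 | 48.3 |
| gamma | 12.0 | 15.9 | 31.9 |
| gamma | 30.0 | 8.1 | 11.6 |

(readings scatter by 0.5 percentage points)

- the earlier runs do not show how much of nucleophile is bound; that part of a forecast is a guess

- part of the electrophile that has reacted at 2.0 d
- share of the unused nucleophile that is free and not bound as protonated nucleophile, at 2.0 d

So here is a bench rule. Take the equivalents of nucleophile, subtract the protic impurity per electrophile, assuming it takes one nucleophile each, and divide by two. For the flask that gives 97.5%, its ceiling. The rule is soft: the delta and zeta ceilings are 47.5% and 72.5%, and those readings stand above them by 2.1 percentage points and 1 point, against a scatter of 0.5 points.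

The rule stops working where the charge meets the demand, which is 2.05 equiv here. Past a ratio of one there is no ceiling to stall at, and hours take over. The flask's ratio is 0.976, just short of that crossing, so you must ask how close it gets in 2.0 d. The gamma run, with the same equivalents, was still 3.1 points under its ceiling at 30.0 h. Carried over unchanged, that gap gives my own rough estimate of 94.4% for the flask. It is no bound: gamma held twice the protic impurity of the flask, and its last reading came earlier than 2.0 d. Two free nucleophiles stand for each electrophile in that gap, so about 6.16% of the unused nucleophile is free, which is a guess, since the earlier runs do not show how much of it is bound.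

The forecast gives 95% (93% to 97%) and 6% (3% to 13%), holding that “each electrophile uses two nucleophiles”. Its 95% stands a little higher than my rough 94.4%.

    electrophile + nucleophile → acid set free + target (k = 15.0 M⁻¹ h⁻¹)
    nucleophile + acid set free ⇌ protonated nucleophile, settled at all times (K = 80000 M⁻¹)
    nucleophile + protic impurity → quenched reagent (k = 1100 M⁻¹ h⁻¹)
    target ⇌ isomer of the product (K = 12.0, k = 0.110 h⁻¹)

The flask gives 95.1% reacted, 2.4 points under its ceiling, with 5.89% of the unused nucleophile free. A neighbour flask with 0.500 equiv of nucleophile has a ceiling of 22.5% and stands at 25.6%, above it as delta was. At 2.00 d the electrophile's half-life by its own step is 1.8 d, longer than the 0.26 d forward half-life of target, and target is made at 0.490 of the rate it is used up. The flask then holds 8.64% target beside 86.5% isomer of the product.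

The earlier runs and the new flask stem from a simulated flask on assumed constants; scatter was added.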